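**Retrosynthetic overview**

1. The C8 ester is made last, from diol 32 and N‑methylurocanic acid 33.
2. Ring C (2,5‑dihydrofuran O–C4–C5=C6–C7) is a cyclic hemiketal: C4 is at the ketone level, C7 is fully substituted, and a cis C5=C6 lies between them. That is the signature of a 3,6‑dihydro‑1,2‑dioxine whose only α‑peroxy hydrogen sits on C4, so ring C is made by contraction of that six‑membered peroxide, itself formed by adding O2 across C4/C7 of the carbocyclic (4Z,6Z)‑diene 27; the same base step unveils C2=C3 by loss of a β‑acetate.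
3. Ring B (ten‑membered carbocycle): C2–C3 by aldol union of aldehyde 14 with dienyl iodide ester 20, then C7–C8 by intramolecular Nozaki–Hiyama–Kishi closure.
4. Ring A (cyclohexene; C1, C10, C14): Ireland–Claisen ring contraction of δ‑lactone 9. C12 (Brown allylation) is the only reagent‑set centre; it is relayed to C14 (cuprate) and then to C1 and C10 ([3,3]) before it becomes sp2.
5. Ring order: temporary δ‑lactone → ring A → ring B → six‑membered peroxide → ring C.

Key step: step 20

Remark: locants C1–C14 are those of the target's bicyclo[8.4.0]tetradecane core (C1/C10 ring fusion, C3 carries CO2Me, C4 hemiketal, C7 methyl carbinol, C8 acyloxy carbon, C14 carries isopropyl); the SMILES is read as (1R,4R,7S,8S,10R,14R), i.e. a trans C1/C10 fusion with the C1 side chain cis to isopropyl; 1, 15, 33 and the named reagents are taken as purchasable; metal alkoxides or enolates that are only protonated on work‑up are not numbered.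

**Route**

Step 1
Reactants: 1 3-[(tert-butyldimethylsilyl)oxy]propanal
Product: 2 ethyl (2Z)-5-[(tert-butyldimethylsilyl)oxy]-2-methylpent-2-enoate
Conditions: KN(SiMe3)2, 18-crown-6, THF, −78 °C
Reagents that add atoms: ethyl 2-[bis(2,2,2-trifluoroethoxy)phosphoryl]propanoate, CCOC(=O)C(C)P(=O)(OCC(F)(F)F)OCC(F)(F)F
Why: Still–Gennari variant of the Horner–Wadsworth–Emmons olefination, in which the trifluoroethyl phosphonate under dissociating conditions collapses kinetically to the (Z)-trisubstituted enoate, fixing the C10=C11 geometry (C9 cis to C12) that step 8 needs.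

Step 2
Reactants: 2 ethyl (2Z)-5-[(tert-butyldimethylsilyl)oxy]-2-methylpent-2-enoate
Product: 3 (2Z)-5-[(tert-butyldimethylsilyl)oxy]-2-methylpent-2-en-1-ol
Conditions: i-Bu2AlH (2.2 equiv), CH2Cl2, −78 °C
Reagents that add atoms: none
Why: 1,2-reduction of the enoate by the aluminium hydride should give the allylic alcohol without touching the silyl ether or the alkene geometry.

Step 3
Reactants: 3 (2Z)-5-[(tert-butyldimethylsilyl)oxy]-2-methylpent-2-en-1-ol
Product: 4 (2Z)-5-[(tert-butyldimethylsilyl)oxy]-2-methylpent-2-enal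
Conditions: Dess–Martin periodinane, NaHCO3, CH2Cl2, 0 °C
Reagents that add atoms: none
Why: buffered Dess–Martin oxidation is non-isomerising, so the (Z)-enal should be obtained intact and is used at once.

Step 4
Reactants: 4 (2Z)-5-[(tert-butyldimethylsilyl)oxy]-2-methylpent-2-enal
Product: 6 (4R,5Z)-8-[(tert-butyldimethylsilyl)oxy]-5-methylocta-1,5-dien-4-ol, via diisopinocampheylborinate ester 5 (not isolated)
Conditions: (+)-Ipc2B(allyl) [antipode from (−)-α-pinene], Et2O, −78 °C; then NaOH, H2O2, 0 °C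
Reagents that add atoms: (+)-B-allyldiisopinocampheylborane, C=CCB(C1CC2CC(C1C)C2(C)C)C1CC2CC(C1C)C2(C)C
Why: Brown allylation through a chair six-membered transition state should deliver allyl to the Re face of the aldehyde at a temperature too low for Z→E isomerisation, setting C12 as R under reagent control, and the oxidative work-up cleaves the borinate.

Step 5
Reactants: 6 (4R,5Z)-8-[(tert-butyldimethylsilyl)oxy]-5-methylocta-1,5-dien-4-ol
Product: 7 (4R,5Z)-8-[(tert-butyldimethylsilyl)oxy]-5-methylocta-1,5-dien-4-yl prop-2-enoate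
Conditions: acryloyl chloride, Et3N, DMAP (cat.), CH2Cl2, 0 °C
Reagents that add atoms: acryloyl chloride, C=CC(Cl)=O
Why: simple O-acylation of the secondary allylic alcohol, which leaves C12 untouched.

Step 6
Reactants: 7 (4R,5Z)-8-[(tert-butyldimethylsilyl)oxy]-5-methylocta-1,5-dien-4-yl prop-2-enoate
Product: 8 (6R)-6-{(2Z)-5-[(tert-butyldimethylsilyl)oxy]pent-2-en-2-yl}-5,6-dihydro-2H-pyran-2-one
Conditions: second-generation Grubbs catalyst (5 mol %), CH2Cl2, 40 °C
Reagents that add atoms: none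
Why: ring-closing metathesis of the acrylate with the terminal alkene should close the six-membered unsaturated lactone, the hindered trisubstituted (Z)-alkene being inert to the catalyst.

Step 7
Reactants: 8 (6R)-6-{(2Z)-5-[(tert-butyldimethylsilyl)oxy]pent-2-en-2-yl}-5,6-dihydro-2H-pyran-2-one
Product: 9 (4S,6R)-6-{(2Z)-5-[(tert-butyldimethylsilyl)oxy]pent-2-en-2-yl}-4-(propan-2-yl)oxan-2-one
Conditions: i-PrMgCl, CuBr·SMe2 (10 mol %), THF, −78 °C; aq. NH4Cl
Reagents that add atoms: isopropylmagnesium chloride, CC(C)[Mg]Cl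
Why: copper-catalysed conjugate addition, in which the isopropyl group should add axially to C14 anti to the pseudo-equatorial alkenyl group at C12 of the half-chair lactone, giving the 4,6-trans lactone (C14 set by substrate control from C12).

Step 8
Reactants: 9 (4S,6R)-6-{(2Z)-5-[(tert-butyldimethylsilyl)oxy]pent-2-en-2-yl}-4-(propan-2-yl)oxan-2-one
Product: 12 (1S,2R,6R)-2-{2-[(tert-butyldimethylsilyl)oxy]ethyl}-3-methyl-6-(propan-2-yl)cyclohex-3-ene-1-carboxylic acid, via ketene silyl acetal 10 (not isolated), via trimethylsilyl ester 11 (not isolated)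
Conditions: LiN(i-Pr)2, Me3SiCl, Et3N, THF, −78 °C; then toluene, 110 °C; then aq. citric acid
Reagents that add atoms: none
Why: Ireland–Claisen rearrangement as a lactone-to-carbocycle ring contraction, in which the C13–C14 tether enforces a boat [3,3] transition state, the new C1–C10 bond forms on the lactone face that carried the alkenyl group (anti to isopropyl, so the carboxyl ends cis to isopropyl on ring A) and the (Z)-alkene holds C9 inside so that it ends trans to the carboxyl, relaying C12 to C1 and C10 as C12 becomes sp2.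

Step 9
Reactants: 12 (1S,2R,6R)-2-{2-[(tert-butyldimethylsilyl)oxy]ethyl}-3-methyl-6-(propan-2-yl)cyclohex-3-ene-1-carboxylic acid
Product: 13 [(1S,2R,6R)-2-{2-[(tert-butyldimethylsilyl)oxy]ethyl}-3-methyl-6-(propan-2-yl)cyclohex-3-en-1-yl]methanol
Conditions: LiAlH4, THF, 0 °C
Reagents that add atoms: none
Why: hydride reduction of the carboxylic acid to the primary alcohol, with no epimerisable centre at risk.

Step 10
Reactants: 13 [(1S,2R,6R)-2-{2-[(tert-butyldimethylsilyl)oxy]ethyl}-3-methyl-6-(propan-2-yl)cyclohex-3-en-1-yl]methanol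
Product: 14 (1S,2R,6R)-2-{2-[(tert-butyldimethylsilyl)oxy]ethyl}-3-methyl-6-(propan-2-yl)cyclohex-3-ene-1-carbaldehyde
Conditions: Dess–Martin periodinane, NaHCO3, CH2Cl2, 0 °C
Reagents that add atoms: none
Why: buffered Dess–Martin oxidation should give the α-branched aldehyde without epimerising C1, and the aldehyde is used directly.

Step 11
Reactants: 15 but-2-yn-1-ol
Product: 17 (2Z)-3-iodobut-2-en-1-ol, via cyclic alkenylaluminate 16 (not isolated)
Conditions: NaAlH2(OCH2CH2OMe)2, THF, 0 °C; then I2, −78 °C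
Reagents that add atoms: iodine, II
Why: hydroxyl-directed trans-hydroalumination (hydride to C2, aluminium to C3 within a five-membered alkoxyaluminate) followed by iododealumination with retention should give the (Z)-iodoalkene only.

Step 12
Reactants: 17 (2Z)-3-iodobut-2-en-1-ol
Product: 18 (2Z)-3-iodobut-2-enal
Conditions: MnO2, CH2Cl2, 23 °C
Reagents that add atoms: none
Why: heterogeneous allylic oxidation with manganese dioxide, which keeps the alkene geometry.

Step 13
Reactants: 18 (2Z)-3-iodobut-2-enal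
Product: 19 (3Z,5Z)-6-iodohepta-3,5-dienoic acid
Conditions: (2-carboxyethyl)triphenylphosphonium bromide, NaN(SiMe3)2 (2 equiv), THF, −78 → 0 °C; then 18, −78 °C; aq. HCl
Reagents that add atoms: (2-carboxyethyl)triphenylphosphonium bromide, OC(=O)CC[P+](c1ccccc1)(c1ccccc1)c1ccccc1.[Br-]
Why: Wittig reaction of the non-stabilised carboxylate ylide under lithium-free conditions should form the new C4=C5 alkene with Z geometry and leave the iodoalkene untouched.

Step 14
Reactants: 19 (3Z,5Z)-6-iodohepta-3,5-dienoic acid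
Product: 20 methyl (3Z,5Z)-6-iodohepta-3,5-dienoate
Conditions: Me3SiCHN2, MeOH/toluene, 0 °C
Reagents that add atoms: trimethylsilyldiazomethane, C[Si](C)(C)C=[N+]=[N-]
Why: O-methylation of the acid under neutral conditions, which avoids conjugation of the β,γ-unsaturated ester.

Step 15
Reactants: 20 methyl (3Z,5Z)-6-iodohepta-3,5-dienoate; 14 (1S,2R,6R)-2-{2-[(tert-butyldimethylsilyl)oxy]ethyl}-3-methyl-6-(propan-2-yl)cyclohex-3-ene-1-carbaldehyde
Product: 23 methyl (3Z,5Z)-2-[(acetyloxy){(1S,2R,6R)-2-{2-[(tert-butyldimethylsilyl)oxy]ethyl}-3-methyl-6-(propan-2-yl)cyclohex-3-en-1-yl}methyl]-6-iodohepta-3,5-dienoate (C2/C3 diastereomer mixture), via lithium enolate 21 (not isolated), via lithium aldolate 22 (not isolated)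
Conditions: LiN(i-Pr)2, THF, −78 °C (20); then 14, −78 °C; then Ac2O, −78 → 0 °C
Reagents that add atoms: acetic anhydride, CC(=O)OC(C)=O
Why: aldol addition of the lithium trienolate through its α-carbon (kinetic α-selectivity at −78 °C with the alkene geometries kept) and O-acetylation of the aldolate in the same flask; C2 and C3 may form as a mixture because both are erased in step 20, and the acetate keeps C2=C3 latent because a conjugated (2,4,6)-triene ester would electrocyclise.

Step 16
Reactants: 23 methyl (3Z,5Z)-2-[(acetyloxy){(1S,2R,6R)-2-{2-[(tert-butyldimethylsilyl)oxy]ethyl}-3-methyl-6-(propan-2-yl)cyclohex-3-en-1-yl}methyl]-6-iodohepta-3,5-dienoate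
Product: 24 methyl (3Z,5Z)-2-[(acetyloxy){(1S,2R,6R)-2-(2-hydroxyethyl)-3-methyl-6-(propan-2-yl)cyclohex-3-en-1-yl}methyl]-6-iodohepta-3,5-dienoate
Conditions: HF·pyridine, pyridine, THF, 0 → 23 °C
Reagents that add atoms: none
Why: fluoride cleavage of the primary silyl ether under buffered conditions to which the acetate, the esters and the iodoalkene are stable.

Step 17
Reactants: 24 methyl (3Z,5Z)-2-[(acetyloxy){(1S,2R,6R)-2-(2-hydroxyethyl)-3-methyl-6-(propan-2-yl)cyclohex-3-en-1-yl}methyl]-6-iodohepta-3,5-dienoate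
Product: 25 methyl (3Z,5Z)-2-[(acetyloxy){(1S,2R,6R)-3-methyl-2-(2-oxoethyl)-6-(propan-2-yl)cyclohex-3-en-1-yl}methyl]-6-iodohepta-3,5-dienoate
Conditions: Dess–Martin periodinane, NaHCO3, CH2Cl2, 0 °C
Reagents that add atoms: none
Why: mild Dess–Martin oxidation of the primary alcohol to the C8 aldehyde without elimination of the β-acetate.

Step 18
Reactants: 25 methyl (3Z,5Z)-2-[(acetyloxy){(1S,2R,6R)-3-methyl-2-(2-oxoethyl)-6-(propan-2-yl)cyclohex-3-en-1-yl}methyl]-6-iodohepta-3,5-dienoate
Product: 26 methyl (1S,4Z,6Z,8S,10R,14R)-2-(acetyloxy)-8-hydroxy-7,11-dimethyl-14-(propan-2-yl)bicyclo[8.4.0]tetradeca-4,6,11-triene-3-carboxylate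
Conditions: CrCl2 (8 equiv), NiCl2 (2 mol %), DMSO, 23 °C, 0.003 M
Reagents that add atoms: none
Why: intramolecular Nozaki–Hiyama–Kishi reaction (zerovalent nickel inserts into C7–I with retention, transmetalation to chromium, addition to the C8 aldehyde) should close ring B under high dilution with the (Z,Z)-diene carried over, and C8 is set by macrocyclic substrate control with the chromium alkoxide on the outer face of the forming ring, which is expected to correspond to 8S.

Step 19
Reactants: 26 methyl (1S,4Z,6Z,8S,10R,14R)-2-(acetyloxy)-8-hydroxy-7,11-dimethyl-14-(propan-2-yl)bicyclo[8.4.0]tetradeca-4,6,11-triene-3-carboxylate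
Product: 27 methyl (1S,4Z,6Z,8S,10R,14R)-2-(acetyloxy)-7,11-dimethyl-14-(propan-2-yl)-8-[(triethylsilyl)oxy]bicyclo[8.4.0]tetradeca-4,6,11-triene-3-carboxylate
Conditions: Et3SiOTf, 2,6-lutidine, CH2Cl2, −78 °C
Reagents that add atoms: triethylsilyl trifluoromethanesulfonate, CC[Si](CC)(CC)OS(=O)(=O)C(F)(F)F
Why: O-silylation of the allylic alcohol with the reactive triflate installs a bulky, non-hydrogen-bonding group at C8 that steers the oxygen in step 20.

Step 20
Reactants: 27 methyl (1S,4Z,6Z,8S,10R,14R)-2-(acetyloxy)-7,11-dimethyl-14-(propan-2-yl)-8-[(triethylsilyl)oxy]bicyclo[8.4.0]tetradeca-4,6,11-triene-3-carboxylate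
Product: 31 methyl (1R,2E,4R,5Z,7S,8S,10R,14R)-4-hydroxy-7,11-dimethyl-14-(propan-2-yl)-8-[(triethylsilyl)oxy]-4,7-epoxybicyclo[8.4.0]tetradeca-2,5,11-triene-3-carboxylate, via endoperoxide 28 (not isolated), via hydroxy enone 29 (not isolated), via alkylidene keto alcohol 30 (not isolated)
Conditions: O2, tetraphenylporphyrin (1 mol %), visible light, CH2Cl2, −40 °C; then Et3N, −40 → 23 °C
Reagents that add atoms: dioxygen, O=O
Why: Singlet oxygen should add in a suprafacial [4+2] cycloaddition across C4 and C7 of the ring-held cisoid (4Z,6Z)-diene, closing the six-membered 1,2-dioxine 28, and Et3N then triggers a Kornblum–DeLaMare rearrangement in which removal of the only α-peroxy hydrogen (C4–H; C7 is quaternary) cleaves the O–O bond to the cis-γ-hydroxy enone 29. The β-keto ester so formed loses acetate from C2 by E1cB (30), and the C7 hydroxyl closes onto the C4 ketone by 5-exo-trig hemiketalisation, so the six-membered peroxide ring is contracted to the five-membered dihydrofuranol of ring C. The closest known reaction types are the dye-sensitised photooxygenation of cis,cis-1,3-cycloalkadienes such as cycloocta-1,3-diene and the amine-induced ring contraction of 3,6-dihydro-1,2-dioxines to cis-γ-hydroxy enones and their lactols. C7 is set in the cycloaddition by C8, oxygen arriving anti to the C8–OSiEt3 bond on the face that carries C8–H; C4 follows from C7 because an oxygen bridge across ring B can only be cis, and the C2=C3 geometry (ester trans to C1) is the ring-compatible one reached by equilibration of the alkylidene keto ester. The step needs [4+2] addition at the conjugated diene and not ene reaction at C11=C12 or at allylic C–H bonds, which the higher reactivity of the conjugated diene and the low temperature should favour, and it needs the base events in order, which is secured because C3–H becomes acidic only once the C4 ketone exists, so no triene is present before oxygenation.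

Step 21
Reactants: 31 methyl (1R,2E,4R,5Z,7S,8S,10R,14R)-4-hydroxy-7,11-dimethyl-14-(propan-2-yl)-8-[(triethylsilyl)oxy]-4,7-epoxybicyclo[8.4.0]tetradeca-2,5,11-triene-3-carboxylate
Product: 32 methyl (1R,2E,4R,5Z,7S,8S,10R,14R)-4,8-dihydroxy-7,11-dimethyl-14-(propan-2-yl)-4,7-epoxybicyclo[8.4.0]tetradeca-2,5,11-triene-3-carboxylate
Conditions: HF·pyridine, pyridine, THF, 0 °C
Reagents that add atoms: none
Why: buffered fluoride cleavage of the secondary triethylsilyl ether, to which the tertiary hemiketal and the enoate should be stable.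

Step 22
Reactants: 32 methyl (1R,2E,4R,5Z,7S,8S,10R,14R)-4,8-dihydroxy-7,11-dimethyl-14-(propan-2-yl)-4,7-epoxybicyclo[8.4.0]tetradeca-2,5,11-triene-3-carboxylate; 33 (2E)-3-(1-methyl-1H-imidazol-4-yl)prop-2-enoic acid
Product: 35 methyl (1R,2E,4R,5Z,7S,8S,10R,14R)-4-hydroxy-7,11-dimethyl-8-{[(2E)-3-(1-methyl-1H-imidazol-4-yl)prop-2-enoyl]oxy}-14-(propan-2-yl)-4,7-epoxybicyclo[8.4.0]tetradeca-2,5,11-triene-3-carboxylate, via mixed pivalic anhydride 34 (not isolated)
Conditions: 33, t-BuCOCl, Et3N, THF, 0 °C; then 32, DMAP, 23 °C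
Reagents that add atoms: none
Why: esterification through the mixed pivalic anhydride with nucleophilic catalysis should acylate only the secondary C8 hydroxyl, the tertiary hemiketal hydroxyl at C4 being far less nucleophilic, and no stereocentre is touched.

**Compound list**

1 | 3-[(tert-butyldimethylsilyl)oxy]propanal | O=CCCO[Si](C)(C)C(C)(C)C | starting material
2 | ethyl (2Z)-5-[(tert-butyldimethylsilyl)oxy]-2-methylpent-2-enoate | CCOC(=O)/C(C)=C\CCO[Si](C)(C)C(C)(C)C | intermediate
3 | (2Z)-5-[(tert-butyldimethylsilyl)oxy]-2-methylpent-2-en-1-ol | OC/C(C)=C\CCO[Si](C)(C)C(C)(C)C | intermediate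
4 | (2Z)-5-[(tert-butyldimethylsilyl)oxy]-2-methylpent-2-enal | O=C/C(C)=C\CCO[Si](C)(C)C(C)(C)C | intermediate
5 | (4R,5Z)-8-[(tert-butyldimethylsilyl)oxy]-5-methylocta-1,5-dien-4-yl diisopinocampheylborinate (isopinocampheyl groups from (−)-α-pinene) | C=CC[C@@H](OB(C1CC2CC(C1C)C2(C)C)C1CC2CC(C1C)C2(C)C)/C(C)=C\CCO[Si](C)(C)C(C)(C)C | intermediate
6 | (4R,5Z)-8-[(tert-butyldimethylsilyl)oxy]-5-methylocta-1,5-dien-4-ol | C=CC[C@@H](O)/C(C)=C\CCO[Si](C)(C)C(C)(C)C | intermediate
7 | (4R,5Z)-8-[(tert-butyldimethylsilyl)oxy]-5-methylocta-1,5-dien-4-yl prop-2-enoate | C=CC[C@@H](OC(=O)C=C)/C(C)=C\CCO[Si](C)(C)C(C)(C)C | intermediate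
8 | (6R)-6-{(2Z)-5-[(tert-butyldimethylsilyl)oxy]pent-2-en-2-yl}-5,6-dihydro-2H-pyran-2-one | O=C1C=CC[C@@H](O1)/C(C)=C\CCO[Si](C)(C)C(C)(C)C | intermediate
9 | (4S,6R)-6-{(2Z)-5-[(tert-butyldimethylsilyl)oxy]pent-2-en-2-yl}-4-(propan-2-yl)oxan-2-one (4,6-trans) | O=C1C[C@@H](C(C)C)C[C@@H](O1)/C(C)=C\CCO[Si](C)(C)C(C)(C)C | intermediate
10 | trimethylsilyl ketene acetal of 9: (2R,4R)-2-{(2Z)-5-[(tert-butyldimethylsilyl)oxy]pent-2-en-2-yl}-4-(propan-2-yl)-6-[(trimethylsilyl)oxy]-3,4-dihydro-2H-pyran | C[Si](C)(C)OC1=C[C@@H](C(C)C)C[C@@H](O1)/C(C)=C\CCO[Si](C)(C)C(C)(C)C | intermediate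
11 | trimethylsilyl (1S,2R,6R)-2-{2-[(tert-butyldimethylsilyl)oxy]ethyl}-3-methyl-6-(propan-2-yl)cyclohex-3-ene-1-carboxylate | C[Si](C)(C)OC(=O)[C@H]1[C@@H](C(C)C)CC=C(C)[C@@H]1CCO[Si](C)(C)C(C)(C)C | intermediate
12 | (1S,2R,6R)-2-{2-[(tert-butyldimethylsilyl)oxy]ethyl}-3-methyl-6-(propan-2-yl)cyclohex-3-ene-1-carboxylic acid | OC(=O)[C@H]1[C@@H](C(C)C)CC=C(C)[C@@H]1CCO[Si](C)(C)C(C)(C)C | intermediate
13 | [(1S,2R,6R)-2-{2-[(tert-butyldimethylsilyl)oxy]ethyl}-3-methyl-6-(propan-2-yl)cyclohex-3-en-1-yl]methanol | OC[C@H]1[C@@H](C(C)C)CC=C(C)[C@@H]1CCO[Si](C)(C)C(C)(C)C | intermediate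
14 | (1S,2R,6R)-2-{2-[(tert-butyldimethylsilyl)oxy]ethyl}-3-methyl-6-(propan-2-yl)cyclohex-3-ene-1-carbaldehyde | O=C[C@H]1[C@@H](C(C)C)CC=C(C)[C@@H]1CCO[Si](C)(C)C(C)(C)C | intermediate
15 | but-2-yn-1-ol | CC#CCO | starting material
16 | sodium 2,2-bis(2-methoxyethoxy)-3-methyl-2,5-dihydro-1,2-oxaaluminol-2-uide (cyclic alkenylaluminate) | CC1=CCO[Al-]1(OCCOC)OCCOC.[Na+] | intermediate
17 | (2Z)-3-iodobut-2-en-1-ol | OC/C=C(/C)I | intermediate
18 | (2Z)-3-iodobut-2-enal | O=C/C=C(/C)I | intermediate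
19 | (3Z,5Z)-6-iodohepta-3,5-dienoic acid | OC(=O)C/C=C\C=C(\C)I | intermediate
20 | methyl (3Z,5Z)-6-iodohepta-3,5-dienoate | COC(=O)C/C=C\C=C(\C)I | intermediate
21 | lithium enolate of 20 | [Li]OC(OC)=C/C=C\C=C(\C)I | intermediate
22 | lithium aldolate from 21 and 14 (C2/C3 mixture) | COC(=O)C(/C=C\C=C(\C)I)C(O[Li])[C@H]1[C@@H](C(C)C)CC=C(C)[C@@H]1CCO[Si](C)(C)C(C)(C)C | intermediate
23 | methyl (3Z,5Z)-2-[(acetyloxy){(1S,2R,6R)-2-{2-[(tert-butyldimethylsilyl)oxy]ethyl}-3-methyl-6-(propan-2-yl)cyclohex-3-en-1-yl}methyl]-6-iodohepta-3,5-dienoate (C2/C3 mixture) | COC(=O)C(/C=C\C=C(\C)I)C(OC(C)=O)[C@H]1[C@@H](C(C)C)CC=C(C)[C@@H]1CCO[Si](C)(C)C(C)(C)C | intermediate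
24 | methyl (3Z,5Z)-2-[(acetyloxy){(1S,2R,6R)-2-(2-hydroxyethyl)-3-methyl-6-(propan-2-yl)cyclohex-3-en-1-yl}methyl]-6-iodohepta-3,5-dienoate | COC(=O)C(/C=C\C=C(\C)I)C(OC(C)=O)[C@H]1[C@@H](C(C)C)CC=C(C)[C@@H]1CCO | intermediate
25 | methyl (3Z,5Z)-2-[(acetyloxy){(1S,2R,6R)-3-methyl-2-(2-oxoethyl)-6-(propan-2-yl)cyclohex-3-en-1-yl}methyl]-6-iodohepta-3,5-dienoate | COC(=O)C(/C=C\C=C(\C)I)C(OC(C)=O)[C@H]1[C@@H](C(C)C)CC=C(C)[C@@H]1CC=O | intermediate
26 | methyl (1S,4Z,6Z,8S,10R,14R)-2-(acetyloxy)-8-hydroxy-7,11-dimethyl-14-(propan-2-yl)bicyclo[8.4.0]tetradeca-4,6,11-triene-3-carboxylate (C2/C3 mixture) | COC(=O)C1C(OC(C)=O)[C@H]2[C@@H](C(C)C)CC=C(C)[C@@H]2C[C@H](O)/C(C)=C\C=C/1 | intermediate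
27 | methyl (1S,4Z,6Z,8S,10R,14R)-2-(acetyloxy)-7,11-dimethyl-14-(propan-2-yl)-8-[(triethylsilyl)oxy]bicyclo[8.4.0]tetradeca-4,6,11-triene-3-carboxylate | COC(=O)C1C(OC(C)=O)[C@H]2[C@@H](C(C)C)CC=C(C)[C@@H]2C[C@H](O[Si](CC)(CC)CC)/C(C)=C\C=C/1 | intermediate
28 | 4,7-epidioxide of 27: methyl 2-(acetyloxy)-4,7-epidioxy-7,11-dimethyl-14-(propan-2-yl)-8-[(triethylsilyl)oxy]bicyclo[8.4.0]tetradeca-5,11-diene-3-carboxylate (peroxide bridge anti to the C8 silyloxy group) | COC(=O)C1C(OC(C)=O)[C@H]2[C@@H](C(C)C)CC=C(C)[C@@H]2C[C@H](O[Si](CC)(CC)CC)[C@]2(C)C=C[C@H]1OO2 | intermediate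
29 | methyl (5Z)-2-(acetyloxy)-7-hydroxy-7,11-dimethyl-4-oxo-14-(propan-2-yl)-8-[(triethylsilyl)oxy]bicyclo[8.4.0]tetradeca-5,11-diene-3-carboxylate | COC(=O)C1C(OC(C)=O)[C@H]2[C@@H](C(C)C)CC=C(C)[C@@H]2C[C@H](O[Si](CC)(CC)CC)[C@@](C)(O)/C=C\C1=O | intermediate
30 | methyl (2E,5Z)-7-hydroxy-7,11-dimethyl-4-oxo-14-(propan-2-yl)-8-[(triethylsilyl)oxy]bicyclo[8.4.0]tetradeca-2,5,11-triene-3-carboxylate | COC(=O)/C1=C/[C@H]2[C@@H](C(C)C)CC=C(C)[C@@H]2C[C@H](O[Si](CC)(CC)CC)[C@@](C)(O)/C=C\C1=O | intermediate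
31 | methyl (1R,2E,4R,5Z,7S,8S,10R,14R)-4-hydroxy-7,11-dimethyl-14-(propan-2-yl)-8-[(triethylsilyl)oxy]-4,7-epoxybicyclo[8.4.0]tetradeca-2,5,11-triene-3-carboxylate | COC(=O)/C1=C/[C@H]2[C@@H](C(C)C)CC=C(C)[C@@H]2C[C@H](O[Si](CC)(CC)CC)[C@]2(C)C=C[C@@]1(O)O2 | intermediate
32 | methyl (1R,2E,4R,5Z,7S,8S,10R,14R)-4,8-dihydroxy-7,11-dimethyl-14-(propan-2-yl)-4,7-epoxybicyclo[8.4.0]tetradeca-2,5,11-triene-3-carboxylate | COC(=O)/C1=C/[C@H]2[C@@H](C(C)C)CC=C(C)[C@@H]2C[C@H](O)[C@]2(C)C=C[C@@]1(O)O2 | intermediate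
33 | (2E)-3-(1-methyl-1H-imidazol-4-yl)prop-2-enoic acid (N-methylurocanic acid) | OC(=O)/C=C/c1cn(C)cn1 | starting material
34 | 2,2-dimethylpropanoic (2E)-3-(1-methyl-1H-imidazol-4-yl)prop-2-enoic anhydride | CC(C)(C)C(=O)OC(=O)/C=C/c1cn(C)cn1 | intermediate
35 | methyl (1R,2E,4R,5Z,7S,8S,10R,14R)-4-hydroxy-7,11-dimethyl-8-{[(2E)-3-(1-methyl-1H-imidazol-4-yl)prop-2-enoyl]oxy}-14-(propan-2-yl)-4,7-epoxybicyclo[8.4.0]tetradeca-2,5,11-triene-3-carboxylate | COC(=O)/C1=C/[C@H]2[C@@H](C(C)C)CC=C(C)[C@@H]2C[C@H](OC(=O)/C=C/c2cn(C)cn2)[C@]2(C)C=C[C@@]1(O)O2 | target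

**Count and risks**

Total steps: 22. Longest linear sequence: 18 steps (steps 1–10 and 15–22, from 1); steps 11–14 make the second fragment.

Steps most likely to fail:

Step 20. Singlet oxygen may react by the ene pathway (allylic hydroperoxidation at C11=C12 or at the twisted diene) or on the wrong diene face, instead of the [4+2] addition anti to the silyloxy group. The fallback sets out from 27 and comes back at 31. The peroxide ring is built by a cation-radical chain and not by a concerted cycloaddition: triplet oxygen with catalytic tris(4-bromophenyl)aminium hexachloroantimonate in CH2Cl2 at −78 °C should oxidise only the conjugated diene (the most easily oxidised π system) and close the dioxine stepwise, without needing a planar cisoid diene. Endoperoxide 28 is then isolated cold and rearranged separately with Et3N to 31. No compound outside the list is made (F0).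

Step 18. Facial selectivity in the addition of the alkenylchromium to the C8 aldehyde may be poor (8R alcohol alongside or instead of 8S), and oligomerisation may compete if dilution is insufficient. The fallback sets out from 26 (as the C8 epimer mixture) and comes back at 26. The centre is erased and reset under reagent control: Dess–Martin oxidation gives the macrocyclic dienone F1, and Corey–Bakshi–Shibata reduction with (R)-2-methyl-CBS-oxazaborolidine and catecholborane in toluene at −78 °C should deliver hydride to give the 8S alcohol 26.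

Step 8. The silyl ketene acetal may decompose (desilylation, C-silylation) before the strained boat transition state of the (Z)-alkenyl substrate is reached. The fallback sets out from 9 and comes back at 14, bypassing 12 and 13. The same C1–C10 bond is made by an aliphatic Claisen rearrangement of a neutral enol ether that tolerates much higher temperature: i-Bu2AlH reduction of 9 gives lactol F2, dehydration with methanesulfonyl chloride and Et3N gives the 3,4-dihydro-2H-pyran F3, and thermolysis at about 200 °C in toluene (sealed tube) through the same tether-enforced boat geometry should give aldehyde 14 directly.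

**Further compounds**

F0 | step 20 | none | none
F1 | step 18 | methyl (1S,4Z,6Z,10R,14R)-2-(acetyloxy)-7,11-dimethyl-8-oxo-14-(propan-2-yl)bicyclo[8.4.0]tetradeca-4,6,11-triene-3-carboxylate | COC(=O)C1C(OC(C)=O)[C@H]2[C@@H](C(C)C)CC=C(C)[C@@H]2CC(=O)/C(C)=C\C=C/1
F2 | step 8 | (4S,6R)-6-{(2Z)-5-[(tert-butyldimethylsilyl)oxy]pent-2-en-2-yl}-4-(propan-2-yl)oxan-2-ol | OC1C[C@@H](C(C)C)C[C@@H](O1)/C(C)=C\CCO[Si](C)(C)C(C)(C)C
F3 | step 8 | (2R,4R)-2-{(2Z)-5-[(tert-butyldimethylsilyl)oxy]pent-2-en-2-yl}-4-(propan-2-yl)-3,4-dihydro-2H-pyran | C1=C[C@@H](C(C)C)C[C@@H](O1)/C(C)=C\CCO[Si](C)(C)C(C)(C)C
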